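Readings and results were computed with made-up constants, and the scatter is random.

The readings of the beta and alpha runs cannot show us how much nucleophile is bound, since they give electrophile and target, so we reach that share through a chain of hand estimates.

in all of them: electrophile 0.10 M

| charge | nucleophile | free base | remark | time |
|---|---|---|---|---|
| beta | 0.087 M | 0.11 M (fed, over 50 s) | run made earlier |  |
| alpha | 0.20 M | 0.11 M (fed, over 50 s) | run made earlier |  |
| flask | 0.130 M | 0.110 M (fed, over 50 s) |  | 2.0 min |

| run | time / s | electrophile / % | target / % |
|---|---|---|---|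
| beta | 20.0 | 58.4 | 22.4 |
| beta | 40.0 | 39.1 | 33.1 |
| beta | 60.0 | 29.2 | 40.0 |
| beta | 80.0 | 23.1 | 44.8 |
| beta | 90.0 | 19.8 | 47.3 |
| beta | 120 | 14.4 | 49.9 |
| alpha | 10.0 | 62.6 | 28.6 |
| alpha | 15.0 | 50.0 | 36.9 |
| alpha | 25.0 | 34.3 | 50.7 |
| alpha | 40.0 | 20.7 | 60.9 |
| alpha | 80.0 | 7.5 | 74.8 |
| alpha | 120 | 2.4 | 77.5 |

(scatter of a reading: 0.5 percentage points)

- part of the electrophile that has reacted at 2.0 min
- share of the unused nucleophile that is free and not bound as protonated nucleophile, at 2.0 min

We work with the fraction left. At 120 s the beta run keeps 14.4 % of its electrophile and the alpha run 2.4 %, so the logarithm of that fraction falls with the nucleophile charged at a slope s = 15.9 M⁻¹. Going from the beta charge to 0.130 M, we reckon that our flask keeps 7.28 %, so the part reacted, c, is 92.7 %.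

A straight line between the same two runs puts the target in our flask at 60.4 %. We assume that each target sets free one acid. Now define the base margin m, the charge of free base less the acid set free so far, a stoichiometric excess. Here m = 0.0496 M.

The weak link is that target line, so we reforge it with a harsher case at our reckoned c. Even if every reacted electrophile became target, the acid would be 0.0927 M, less than the 0.110 M of base, and m would still be 0.0173 M. We therefore commit to c = 92.7 % and, if free base takes acid ahead of nucleophile, which remains our guess, put the free share of the unused nucleophile, fr, near 100 %.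

The forecast puts c at 92.5 % (90 % to 95 %) and parts from us on fr, which it puts at 75 % (50 % to 95 %), saying “Acid balance suggests somewhat more in the flask”.

The flask gives c = 92.0 % and fr = 99.9 %.

    nucleophile + acid set free ⇌ protonated nucleophile, settled at all times (K = 97.0 M⁻¹)
    crystals ⇌ acid set free, rate k2*(cs2 - [acid set free]) while solid is left; crystals form when [acid set free] > cs2 (solubility = 1.40 mM, k = 0.710 s⁻¹)
    electrophile + nucleophile → acid set free + target (k = 0.200 M⁻¹ s⁻¹)
    acid set free + free base ⇌ salt of the base, settled at all times (K = 1.30 × 10⁵ M⁻¹)
    2 electrophile → self-condensation product (k = 0.0830 M⁻¹ s⁻¹)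

At 2.00 min our flask holds 0.0653 M of salt of the base against 7.03 × 10⁻⁵ M of protonated nucleophile, and its 65.4 % of target gives it a margin m of 0.0446 M. The neighbour flask with 0.044 M of free base makes 62.9 % of target, so its margin m is negative, a shortfall of 0.0189 M, and in that neighbour flask fr is 86.6 %.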